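**Strategy**

Everything rests on cutting the bond between C8 of the A ring and the lavandulyl CH2 (C1''). C8 lies between the pyranone oxygen O1 and the C7 oxygen and para to the C5 methoxy group, so a 5,7-dioxygenated chromone should be iodinated there; C1'' is a primary carbon one bond away from the C2'' stereocentre. The key step is a Negishi coupling of (S)-lavandulylzinc iodide, made by auxiliary-controlled deconjugative prenylation, with 8-iodo-5-methoxy-7-silyloxychromone: it installs the complete C10 chain with its stereocentre in one operation. The C2 stereocentre then comes from a rhodium-catalysed asymmetric addition of the B-ring boronate, followed by global desilylation.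

Key step: step 8

Assumption: the (2R)-lavandulyl centre of the target corresponds spatially to (S)-lavandulol, because replacing OH by the aryl carbon reverses the CIP ranking of CH2X and isopropenyl; compounds 1, 2, 4, 9 and 16 are taken as commercial.

**Route**

Step 1
Reactants: 1 (S)-4-benzyloxazolidin-2-one; 2 3-methylbut-2-enoyl chloride
Product: 3 (S)-4-benzyl-3-(3-methylbut-2-enoyl)oxazolidin-2-one
Conditions: n-BuLi, THF, −78 °C; then 2, −78 → 0 °C
Reagents that add atoms: none
Why: N-acylation of the lithiated oxazolidinone by the acid chloride (Evans imide formation); no stereocentre is formed and the auxiliary centre is untouched.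

Step 2
Reactants: 3 (S)-4-benzyl-3-(3-methylbut-2-enoyl)oxazolidin-2-one; 4 prenyl bromide (1-bromo-3-methylbut-2-ene)
Product: 6 (S)-4-benzyl-3-[(S)-5-methyl-2-(prop-1-en-2-yl)hex-4-enoyl]oxazolidin-2-one, via sodium dienolate 5 (not isolated)
Conditions: NaHMDS, THF, −78 °C; then 4, −78 → −20 °C
Reagents that add atoms: none
Why: Deconjugative Evans alkylation: γ-deprotonation gives the chelated (Z)-dienolate, which should be alkylated at the α-carbon on the face opposite the C4 benzyl group, setting the α-centre as S and turning the conjugated alkene into the isopropenyl group.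

Step 3
Reactants: 6 (S)-4-benzyl-3-[(S)-5-methyl-2-(prop-1-en-2-yl)hex-4-enoyl]oxazolidin-2-one
Product: 7 (S)-lavandulol [(S)-5-methyl-2-(prop-1-en-2-yl)hex-4-en-1-ol]
Conditions: LiBH4, MeOH (1 equiv), Et2O, 0 °C
Reagents that add atoms: none
Why: Reductive cleavage of the imide by lithium borohydride should give the primary alcohol and release the auxiliary without enolising the β,γ-unsaturated α-centre.

Step 4
Reactants: 7 (S)-lavandulol
Product: 8 (S)-lavandulyl iodide [(3S)-3-(iodomethyl)-2,6-dimethylhepta-1,5-diene]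
Conditions: I2, PPh3, imidazole, CH2Cl2, 0 °C → rt
Reagents that add atoms: iodine, II
Why: Appel-type iodination through the alkoxyphosphonium iodide with SN2 displacement at the CH2 group; the adjacent stereocentre is not involved.

Step 5
Reactants: 9 1-(2,4-dihydroxy-6-methoxyphenyl)ethan-1-one
Product: 10 1-[2-hydroxy-6-methoxy-4-(triisopropylsilyloxy)phenyl]ethan-1-one
Conditions: TIPSCl (1.05 equiv), imidazole, CH2Cl2, 0 °C → rt
Reagents that add atoms: triisopropylsilyl chloride, CC(C)[Si](Cl)(C(C)C)C(C)C
Why: Selective silylation of the more acidic, non-chelated para-hydroxyl; the ortho-hydroxyl is hydrogen-bonded to the ketone and stays free for the ring closure.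

Step 6
Reactants: 10 1-[2-hydroxy-6-methoxy-4-(triisopropylsilyloxy)phenyl]ethan-1-one
Product: 12 5-methoxy-7-(triisopropylsilyloxy)-4H-chromen-4-one, via enaminone 11 (not isolated)
Conditions: Me2NCH(OMe)2, toluene, 90 °C; then AcOH, 60 °C
Reagents that add atoms: N,N-dimethylformamide dimethyl acetal, COC(OC)N(C)C
Why: Enaminone formation at the acetyl methyl group, then acid-promoted addition–elimination by the ortho-phenol with loss of dimethylamine, should give the chromone; aryl silyl ethers tolerate acetic acid.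

Step 7
Reactants: 12 5-methoxy-7-(triisopropylsilyloxy)-4H-chromen-4-one
Product: 13 8-iodo-5-methoxy-7-(triisopropylsilyloxy)-4H-chromen-4-one
Conditions: NIS, TFA (cat.), MeCN, 0 °C → rt
Reagents that add atoms: N-iodosuccinimide, O=C1CCC(=O)N1I
Why: Electrophilic aromatic iodination; C8 is para to the 5-methoxy group, ortho to the 7-silyloxy group and to O1, and less hindered than C6, which sits between the methoxy and the bulky silyloxy group.

Step 8
Reactants: 8 (S)-lavandulyl iodide; 13 8-iodo-5-methoxy-7-(triisopropylsilyloxy)-4H-chromen-4-one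
Product: 15 5-methoxy-8-[(2R)-5-methyl-2-(prop-1-en-2-yl)hex-4-en-1-yl]-7-(triisopropylsilyloxy)-4H-chromen-4-one, via (S)-lavandulylzinc iodide 14 (not isolated)
Conditions: 8, Zn dust (BrCH2CH2Br/TMSCl-activated), LiCl, THF, 40 °C; then 13, Pd(OAc)2 (2 mol %), SPhos (4 mol %), THF/NMP, rt → 45 °C
Reagents that add atoms: none
Why: Zinc inserts into the primary C–I bond of 8 to give the alkylzinc iodide 14; Pd(0) adds oxidatively to the C8–I bond of 13, the lavandulyl CH2 is transferred from zinc to palladium and reductive elimination forms the C8–CH2 bond. The closest known reaction type is the Negishi C(sp2)–C(sp3) coupling of primary alkylzinc halides with di-ortho-substituted aryl halides under biarylphosphine–palladium catalysis. No ring is closed. No stereocentre is created; the existing centre is β to zinc and to palladium, is not touched by either metal–carbon bond, and a homoallylic zinc reagent should not rearrange through a cyclopropylcarbinyl form at these temperatures. The step needs reductive elimination to outrun β-hydride elimination (which would remove the hydrogen of that centre) and protodeiodination; the bulky electron-rich ligand and the two ortho oxygen substituents on the aryl–palladium unit should secure this. Site selectivity is fixed by the iodine at C8, and the chromone carbonyl, enol ether and silyl ether are inert to an alkylzinc halide.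

Step 9
Reactants: 16 4-bromobenzene-1,3-diol
Product: 17 1-bromo-2,4-bis(tert-butyldimethylsilyloxy)benzene
Conditions: TBSCl, imidazole, DMF, rt
Reagents that add atoms: tert-butyldimethylsilyl chloride, CC(C)(C)[Si](C)(C)Cl
Why: Standard silylation of both phenols, giving fluoride-labile protection that survives the later palladium and rhodium steps.

Step 10
Reactants: 17 1-bromo-2,4-bis(tert-butyldimethylsilyloxy)benzene
Product: 18 2-[2,4-bis(tert-butyldimethylsilyloxy)phenyl]-4,4,5,5-tetramethyl-1,3,2-dioxaborolane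
Conditions: B2pin2, Pd(dppf)Cl2 (3 mol %), KOAc, dioxane, 85 °C
Reagents that add atoms: bis(pinacolato)diboron, CC1(C)OB(B2OC(C)(C)C(C)(C)O2)OC1(C)C
Why: Miyaura borylation of the aryl bromide; it avoids an ortho-lithiated aryl silyl ether, which could undergo O-to-C silyl migration.

Step 11
Reactants: 15 5-methoxy-8-[(2R)-5-methyl-2-(prop-1-en-2-yl)hex-4-en-1-yl]-7-(triisopropylsilyloxy)-4H-chromen-4-one; 18 2-[2,4-bis(tert-butyldimethylsilyloxy)phenyl]-4,4,5,5-tetramethyl-1,3,2-dioxaborolane
Product: 19 (2S)-2-[2,4-bis(tert-butyldimethylsilyloxy)phenyl]-5-methoxy-8-[(2R)-5-methyl-2-(prop-1-en-2-yl)hex-4-en-1-yl]-7-(triisopropylsilyloxy)chroman-4-one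
Conditions: [RhCl(C2H4)2]2 (2.5 mol %), (S,S)-Ph-bod (5.5 mol %), KOH (10 mol %), dioxane/H2O 10:1, 40 °C
Reagents that add atoms: none
Why: Rhodium-catalysed asymmetric 1,4-addition of the aryl group to chromone C2 (Hayashi–Miyaura reaction); the chiral diene controls the face of aryl-rhodium insertion, the (S,S)-ligand is expected to give 2S by analogy with its sense on cyclic enones (the antipode would be used if the sense proves opposite), and the isolated alkenes should not react.

Step 12
Reactants: 19 (2S)-2-[2,4-bis(tert-butyldimethylsilyloxy)phenyl]-5-methoxy-8-[(2R)-5-methyl-2-(prop-1-en-2-yl)hex-4-en-1-yl]-7-(triisopropylsilyloxy)chroman-4-one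
Product: 20 kurarinone
Conditions: TBAF, AcOH (1:1, 3.5 equiv), THF, 0 °C
Reagents that add atoms: none
Why: Fluoride cleaves the three aryl silyl ethers; the acetic acid buffer keeps the medium non-basic, so the flavanone should not ring-open (no epimerisation at C2) and the 7-hydroxyl should not add to the isopropenyl group.

**Compound list**

1 | (S)-4-benzyloxazolidin-2-one | O=C1N[C@@H](Cc2ccccc2)CO1 | starting material
2 | 3-methylbut-2-enoyl chloride | CC(C)=CC(=O)Cl | starting material
3 | (S)-4-benzyl-3-(3-methylbut-2-enoyl)oxazolidin-2-one | CC(C)=CC(=O)N1[C@@H](Cc2ccccc2)COC1=O | intermediate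
4 | prenyl bromide (1-bromo-3-methylbut-2-ene) | CC(C)=CCBr | starting material
5 | sodium (Z)-dienolate of 3 | C=C(C)/C=C(\[O-])N1[C@@H](Cc2ccccc2)COC1=O.[Na+] | intermediate
6 | (S)-4-benzyl-3-[(S)-5-methyl-2-(prop-1-en-2-yl)hex-4-enoyl]oxazolidin-2-one | C=C(C)[C@H](CC=C(C)C)C(=O)N1[C@@H](Cc2ccccc2)COC1=O | intermediate
7 | (S)-lavandulol | C=C(C)[C@H](CC=C(C)C)CO | intermediate
8 | (S)-lavandulyl iodide | C=C(C)[C@H](CC=C(C)C)CI | intermediate
9 | 1-(2,4-dihydroxy-6-methoxyphenyl)ethan-1-one | CC(=O)c1c(O)cc(O)cc1OC | starting material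
10 | 1-[2-hydroxy-6-methoxy-4-(triisopropylsilyloxy)phenyl]ethan-1-one | CC(=O)c1c(O)cc(O[Si](C(C)C)(C(C)C)C(C)C)cc1OC | intermediate
11 | (E)-3-(dimethylamino)-1-[2-hydroxy-6-methoxy-4-(triisopropylsilyloxy)phenyl]prop-2-en-1-one | CN(C)/C=C/C(=O)c1c(O)cc(O[Si](C(C)C)(C(C)C)C(C)C)cc1OC | intermediate
12 | 5-methoxy-7-(triisopropylsilyloxy)-4H-chromen-4-one | COc1cc(O[Si](C(C)C)(C(C)C)C(C)C)cc2occc(=O)c12 | intermediate
13 | 8-iodo-5-methoxy-7-(triisopropylsilyloxy)-4H-chromen-4-one | COc1cc(O[Si](C(C)C)(C(C)C)C(C)C)c(I)c2occc(=O)c12 | intermediate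
14 | (S)-lavandulylzinc iodide | C=C(C)[C@H](CC=C(C)C)C[Zn]I | intermediate
15 | 5-methoxy-8-[(2R)-5-methyl-2-(prop-1-en-2-yl)hex-4-en-1-yl]-7-(triisopropylsilyloxy)-4H-chromen-4-one | C=C(C)[C@H](CC=C(C)C)Cc1c(O[Si](C(C)C)(C(C)C)C(C)C)cc(OC)c2c(=O)ccoc12 | intermediate
16 | 4-bromobenzene-1,3-diol | Oc1ccc(Br)c(O)c1 | starting material
17 | 1-bromo-2,4-bis(tert-butyldimethylsilyloxy)benzene | CC(C)(C)[Si](C)(C)Oc1ccc(Br)c(O[Si](C)(C)C(C)(C)C)c1 | intermediate
18 | 2-[2,4-bis(tert-butyldimethylsilyloxy)phenyl]-4,4,5,5-tetramethyl-1,3,2-dioxaborolane | CC(C)(C)[Si](C)(C)Oc1ccc(B2OC(C)(C)C(C)(C)O2)c(O[Si](C)(C)C(C)(C)C)c1 | intermediate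
19 | (2S)-2-[2,4-bis(tert-butyldimethylsilyloxy)phenyl]-5-methoxy-8-[(2R)-5-methyl-2-(prop-1-en-2-yl)hex-4-en-1-yl]-7-(triisopropylsilyloxy)chroman-4-one | C=C(C)[C@H](CC=C(C)C)Cc1c(O[Si](C(C)C)(C(C)C)C(C)C)cc(OC)c2c1O[C@H](c1ccc(O[Si](C)(C)C(C)(C)C)cc1O[Si](C)(C)C(C)(C)C)CC2=O | intermediate
20 | kurarinone | C=C(C)[C@H](CC=C(C)C)Cc1c(O)cc(OC)c2c1O[C@H](c1ccc(O)cc1O)CC2=O | target

**Step count**

Total: 12 steps. Longest linear sequence: 7 steps (steps 1, 2, 3, 4, 8, 11, 12).

**Steps most likely to fail and fallbacks**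

Step 11. The hindered, electron-rich ortho-silyloxy boronate may give poor facial selectivity in the aryl transfer, and the catalytic hydroxide may erode the C2 configuration through reversible opening of the pyranone ring. The fallback sets out from 15 and 18. An achiral rhodium catalyst ([Rh(OH)(cod)]2, dioxane/H2O, 50 °C) would add the aryl group without facial control to give the C2-epimeric flavanone mixture F2. Asymmetric transfer hydrogenation under kinetic-resolution control (RuCl(p-cymene)(TsDPEN), HCO2H/Et3N, the catalyst antipode chosen so that the 2R epimer reacts) would reduce that epimer to the cis-flavan-4-ol F3 and leave the 2S ketone. The fallback rejoins the route at 19.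

Step 8. Transmetalation to the di-ortho-substituted aryl–palladium species may be slow, allowing protodeiodination, or β-hydride elimination at the alkyl–palladium stage may scramble the lavandulyl centre. The fallback sets out from 8 and 13 and replaces the zinc reagent by a boron ate complex. Iodine–lithium exchange on 8 (t-BuLi, Et2O, −78 °C) and trapping with B-methoxy-9-BBN would give lithium B-methoxy-B-[(S)-lavandulyl]-9-borabicyclo[3.3.1]nonanate F1. This would be coupled with 13 under B-alkyl Suzuki–Miyaura conditions (PdCl2(dppf), K3PO4, DMF/THF, rt). The fallback rejoins the route at 15.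

Step 7. Iodination may be diverted to C6 or to C3 of the pyranone ring. The fallback sets out from 10 and fixes the site before the ring is closed, using the hydrogen-bonded phenol as the directing element. Iodination ortho to that hydroxyl (BnMe3N+ ICl2−, CaCO3, CH2Cl2/MeOH) would give 1-[2-hydroxy-3-iodo-6-methoxy-4-(triisopropylsilyloxy)phenyl]ethan-1-one F4. Condensation with DMF dimethyl acetal would give the iodo-enaminone F5, which would be cyclised in acetic acid. The fallback rejoins the route at 13.

**Further compounds**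

F1 | step 8 | lithium B-methoxy-B-[(S)-lavandulyl]-9-borabicyclo[3.3.1]nonanate | C=C(C)[C@H](CC=C(C)C)C[B-]1(OC)C2CCCC1CCC2.[Li+]
F2 | step 11 | C2-epimeric mixture of 2-[2,4-bis(tert-butyldimethylsilyloxy)phenyl]-5-methoxy-8-[(2R)-5-methyl-2-(prop-1-en-2-yl)hex-4-en-1-yl]-7-(triisopropylsilyloxy)chroman-4-one | C=C(C)[C@H](CC=C(C)C)Cc1c(O[Si](C(C)C)(C(C)C)C(C)C)cc(OC)c2c1OC(c1ccc(O[Si](C)(C)C(C)(C)C)cc1O[Si](C)(C)C(C)(C)C)CC2=O
F3 | step 11 | (2R,4R)-2-[2,4-bis(tert-butyldimethylsilyloxy)phenyl]-5-methoxy-8-[(2R)-5-methyl-2-(prop-1-en-2-yl)hex-4-en-1-yl]-7-(triisopropylsilyloxy)chroman-4-ol | C=C(C)[C@H](CC=C(C)C)Cc1c(O[Si](C(C)C)(C(C)C)C(C)C)cc(OC)c2c1O[C@@H](c1ccc(O[Si](C)(C)C(C)(C)C)cc1O[Si](C)(C)C(C)(C)C)C[C@H]2O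
F4 | step 7 | 1-[2-hydroxy-3-iodo-6-methoxy-4-(triisopropylsilyloxy)phenyl]ethan-1-one | CC(=O)c1c(O)c(I)c(O[Si](C(C)C)(C(C)C)C(C)C)cc1OC
F5 | step 7 | (E)-3-(dimethylamino)-1-[2-hydroxy-3-iodo-6-methoxy-4-(triisopropylsilyloxy)phenyl]prop-2-en-1-one | CN(C)/C=C/C(=O)c1c(O)c(I)c(O[Si](C(C)C)(C(C)C)C(C)C)cc1OC
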